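**Retrosynthetic overview**
1. The core is a nortricyclene (tricyclo[2.2.1.0²,⁶]heptane) fused to a cyclohexane; a nortricyclene is a norbornene plus one 1,3-bond, so the ring-fusion bond between the CH2OAc-bearing quaternary carbon and the neighbouring quaternary apex carbon is a Diels–Alder bond of a cyclopentadiene.
2. Enabling feature: on the cyclohexane the CH2OAc carbon and the oxygen of the ring C–OAc are 1,4-cis, so they can be tied as a δ-lactone (CH2OAc raised to the carboxyl level) whose (Z)-α-(tosyloxymethylidene) group is the dienophile, with the cyclopentadiene hanging from the lactone C6 through the CMe2 carbon.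
3. Key step: dehydration of a tertiary cyclopentenol to equilibrating cyclopentadienes and a transannular intramolecular Diels–Alder reaction, which closes the cyclohexane (as a 2-oxabicyclo[2.2.2]octanone) and the bicyclo[2.2.1]heptene in one operation and sets both quaternary carbons.
4. After it: homoallyl-to-cyclopropylcarbinyl acetolysis of the exo tosylate (cyclopropane and the third C–O), LiAlH4 opening of the lactone tether, peracetylation, debenzylation.
5. Before it: Stork–Danheiser union of isobutyronitrile with 3-ethoxycyclopentenone, MeLi, Brown alkoxyallylboration, chelation-controlled reduction, hydroformylation to the lactone, formylation and enol tosylation. Ring order: δ-lactone, then cyclohexane plus norbornene, then cyclopropane.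

Key step: step 11

Remark on the chemistry: the tertiary carbinol carbon made in step 2 forms in both configurations; compounds 6 to 22 are carried as mixtures at that carbon (drawn without descriptor) because it becomes sp2 in step 11, and lactol 18 is an anomer mixture.

**Step 1**
Reactants: 1 isobutyronitrile; 2 3-ethoxycyclopent-2-en-1-one
Product: 5 2-methyl-2-(3-oxocyclopent-1-en-1-yl)propanenitrile, via 2-lithio-2-methylpropanenitrile 3 (not isolated), via lithium alkoxide adduct 4 (not isolated)
Conditions: LDA, THF, −78 °C; then 2, −78 → 0 °C; 2 M HCl, rt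
Reagents that add atoms: water, O
Why: Stork–Danheiser alkylative carbonyl transposition: the nitrile-stabilised tertiary carbanion adds to the vinylogous ester carbonyl, and acid hydrolysis of the enol ether with loss of water and ethanol should give the 3-substituted enone, joining the future CMe2 carbon to the five-membered ring; no stereocentre is formed.

**Step 2**
Reactants: 5 2-methyl-2-(3-oxocyclopent-1-en-1-yl)propanenitrile
Product: 6 2-(3-hydroxy-3-methylcyclopent-1-en-1-yl)-2-methylpropanenitrile
Conditions: MeLi, CeCl3, THF, −78 °C; aq. NH4Cl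
Reagents that add atoms: methyllithium, C[Li]
Why: Cerium-mediated 1,2-addition to the enone (β-carbon fully substituted, hindered tertiary nitrile inert at −78 °C) should give the tertiary allylic alcohol, a non-oxidisable mask of the cyclopentadiene; its configuration is irrelevant.

**Step 3**
Reactants: 6 2-(3-hydroxy-3-methylcyclopent-1-en-1-yl)-2-methylpropanenitrile
Product: 8 2-(3-hydroxy-3-methylcyclopent-1-en-1-yl)-2-methylpropanal, via aldimine 7 (not isolated)
Conditions: DIBAL-H (2.2 equiv), CH2Cl2, −78 °C; aq. Rochelle salt, then aq. NH4Cl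
Reagents that add atoms: water, O
Why: DIBAL-H reduction of a hindered nitrile stops at the aluminium aldimine, which mild aqueous work-up should hydrolyse to the non-enolisable aldehyde.

**Step 4**
Reactants: 8 2-(3-hydroxy-3-methylcyclopent-1-en-1-yl)-2-methylpropanal; 9 allyl benzyl ether
Product: 14 (3S,4S)-4-(benzyloxy)-2-(3-hydroxy-3-methylcyclopent-1-en-1-yl)-2-methylhex-5-en-3-ol, via (Z)-3-(benzyloxy)allyllithium 10 (not isolated), via lithium allyl(methoxy)borate complex 11 (not isolated), via B-[(Z)-3-(benzyloxy)allyl]diisopinocampheylborane 12 (not isolated), via diisopinocampheylborinate ester 13 (not isolated)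
Conditions: 9, s-BuLi, THF, −78 °C; (+)-Ipc2BOMe [from (−)-α-pinene]; BF3·OEt2; then 8, −78 °C → rt; ethanolamine
Reagents that add atoms: none
Why: Brown γ-alkoxyallylboration: the (Z)-γ-alkoxyallylborane adds through a closed chair transition state to give the syn diol monoether, and the isopinocampheyl groups from (−)-α-pinene select the aldehyde face that makes the ether-bearing carbon S; only the aldehyde reacts at −78 °C.

**Step 5**
Reactants: 14 (3S,4S)-4-(benzyloxy)-2-(3-hydroxy-3-methylcyclopent-1-en-1-yl)-2-methylhex-5-en-3-ol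
Product: 15 (4S)-4-(benzyloxy)-2-(3-hydroxy-3-methylcyclopent-1-en-1-yl)-2-methylhex-5-en-3-one
Conditions: Dess–Martin periodinane, NaHCO3, CH2Cl2, 0 °C
Reagents that add atoms: none
Why: Buffered Dess–Martin oxidation should convert the secondary alcohol (the tertiary one cannot react) to the ketone without disturbing the adjacent ether stereocentre.

**Step 6**
Reactants: 15 (4S)-4-(benzyloxy)-2-(3-hydroxy-3-methylcyclopent-1-en-1-yl)-2-methylhex-5-en-3-one
Product: 16 (3R,4S)-4-(benzyloxy)-2-(3-hydroxy-3-methylcyclopent-1-en-1-yl)-2-methylhex-5-en-3-ol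
Conditions: Zn(BH4)2, Et2O, −30 °C; aq. NH4Cl
Reagents that add atoms: none
Why: Chelation-controlled (Cram chelate) reduction: zinc bridges the carbonyl and benzyloxy oxygens and hydride enters from the side of the small hydrogen, which should give the anti (3R,4S) alcohol needed for the cis ring diol.

**Step 7**
Reactants: 16 (3R,4S)-4-(benzyloxy)-2-(3-hydroxy-3-methylcyclopent-1-en-1-yl)-2-methylhex-5-en-3-ol
Product: 18 (5S,6R)-5-(benzyloxy)-6-[2-(3-hydroxy-3-methylcyclopent-1-en-1-yl)propan-2-yl]oxan-2-ol, via hydroxy aldehyde 17 (not isolated)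
Conditions: Rh(acac)(CO)2 (1 mol%), BiPhePhos (2 mol%), CO/H2 (1:1, 5 bar), PhMe, 60 °C
Reagents that add atoms: carbon monoxide, [C-]#[O+]
Why: Linear-selective rhodium/bisphosphite hydroformylation of the terminal vinyl group (the trisubstituted ring alkene is inert) should give the δ-hydroxy aldehyde, which closes to the six-membered lactol.

**Step 8**
Reactants: 18 (5S,6R)-5-(benzyloxy)-6-[2-(3-hydroxy-3-methylcyclopent-1-en-1-yl)propan-2-yl]oxan-2-ol
Product: 19 (5S,6R)-5-(benzyloxy)-6-[2-(3-hydroxy-3-methylcyclopent-1-en-1-yl)propan-2-yl]oxan-2-one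
Conditions: TPAP (5 mol%), NMO, 4 Å MS, CH2Cl2, rt
Reagents that add atoms: none
Why: Ley–Griffith oxidation of the lactol should give the δ-lactone under neutral conditions; the tertiary alcohol cannot be oxidised.

**Step 9**
Reactants: 19 (5S,6R)-5-(benzyloxy)-6-[2-(3-hydroxy-3-methylcyclopent-1-en-1-yl)propan-2-yl]oxan-2-one
Product: 21 (3Z,5S,6R)-5-(benzyloxy)-3-(hydroxymethylidene)-6-[2-(3-hydroxy-3-methylcyclopent-1-en-1-yl)propan-2-yl]oxan-2-one, via dilithium lactone enolate 20 (not isolated)
Conditions: LDA (2.3 equiv), THF, −78 °C; HCO2Et, −78 → −20 °C; aq. NH4Cl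
Reagents that add atoms: ethyl formate, CCOC=O
Why: Claisen-type C-formylation of the lactone enolate (the hindered tertiary alkoxide is a spectator at low temperature) should give the α-formyl lactone, held as the hydrogen-bonded hydroxymethylidene tautomer.

**Step 10**
Reactants: 21 (3Z,5S,6R)-5-(benzyloxy)-3-(hydroxymethylidene)-6-[2-(3-hydroxy-3-methylcyclopent-1-en-1-yl)propan-2-yl]oxan-2-one
Product: 22 (3Z,5S,6R)-5-(benzyloxy)-6-[2-(3-hydroxy-3-methylcyclopent-1-en-1-yl)propan-2-yl]-3-{[(4-methylbenzenesulfonyl)oxy]methylidene}oxan-2-one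
Conditions: TsCl, TMEDA, LiCl, MeCN, 0 °C
Reagents that add atoms: 4-methylbenzenesulfonyl chloride, Cc1ccc(cc1)S(Cl)(=O)=O
Why: Stereodefined enol tosylation: O-sulfonylation of the lithium-chelated enolate, in which the enolate oxygen is held cis to the lactone carbonyl, should give the Z enol tosylate, the geometry that later places the tosylate exo.

**Step 11**
Reactants: 22 (3Z,5S,6R)-5-(benzyloxy)-6-[2-(3-hydroxy-3-methylcyclopent-1-en-1-yl)propan-2-yl]-3-{[(4-methylbenzenesulfonyl)oxy]methylidene}oxan-2-one
Product: 24 pentacyclic Diels–Alder adduct (lactone-bridged cyclohexane fused to a 2-methylnorborn-2-ene with exo tosylate), via cyclopentadiene 23 (not isolated)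
Conditions: PPTS (10 mol%), 4 Å MS, PhMe (5 mM), 100 °C
Reagents that add atoms: none
Why: PPTS ionises the tertiary allylic alcohol and the cyclopentenyl cation loses a proton, so that both carbinol epimers give cyclopentadienes which interconvert by 1,5-hydrogen shifts and reversible protonation and drain through the one tautomer, 23, that carries the side chain on a diene terminus and has a free CH at the other. 23 reacts in a concerted suprafacial [4+2] cycloaddition, the closest precedent being the thermal type-1 intramolecular Diels–Alder reaction of 1-alkylcyclopentadienes with acrylate-type dienophiles on four-atom tethers; bonding is asynchronous, the unsubstituted diene terminus (largest HOMO coefficient) leading at the tosyloxy-bearing β-carbon so that the bond between the two fully substituted carbons can lag. That lagging bond closes the cyclohexane through the CH2–CH(OBn)–CH(O)–CMe2 tether and at the same time spans the 3- and 6-positions of the boat δ-lactone (a 2-oxabicyclo[2.2.2]octan-3-one), while the leading bond completes the bicyclo[2.2.1]heptene. The configuration of the lactone α-carbon is dictated by the stereocentre at C6 of the lactone, because the diene hangs from that carbon and can reach only the syn face of the alkylidene; the bridgehead carbons follow from the approach that puts the lactone carbonyl on the side of the cyclopentadiene CH2 (exo), the usual preference of α-alkylidene lactones and methacrylates because the ring CH2 avoids that CH2; the tosyloxy carbon follows from the Z geometry (tosylate exo). The step needs this face selectivity and reaction through the CH-terminated rather than the methyl-terminated diene tautomer, the latter secured by the steric cost of bonding at the methylated carbon, and the 5 mM dilution suppresses dimerisation.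

**Step 12**
Reactants: 24 pentacyclic Diels–Alder adduct
Product: 25 nortricyclyl acetate lactone
Conditions: AcOH, NaOAc, 100 °C
Reagents that add atoms: acetic acid, CC(O)=O
Why: Buffered acetolysis of an exo-norbornenyl tosylate: the methyl-substituted alkene carbon displaces the exo tosylate from the endo side (homoallyl to cyclopropylcarbinyl), closing the cyclopropane, and acetate should capture the cation at the carbinyl carbon anti to the new cyclopropane bond and from the open CH2-bridge side, which sets the configuration of the secondary acetate.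

**Step 13**
Reactants: 25 nortricyclyl acetate lactone
Product: 26 benzyl-protected triol
Conditions: LiAlH4, THF, 0 °C → reflux; Fieser work-up
Reagents that add atoms: none
Why: Hydride reduction should open the lactone tether to the primary and the hindered secondary alcohol and cleave the acetate, with no stereocentre touched.

**Step 14**
Reactants: 26 benzyl-protected triol
Product: 27 triacetate benzyl ether
Conditions: Ac2O, pyridine, DMAP, 40 °C
Reagents that add atoms: acetic anhydride, CC(=O)OC(C)=O
Why: DMAP-catalysed acylation should esterify all three free hydroxyls while the benzyl ether keeps the fourth oxygen masked.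

**Step 15**
Reactants: 27 triacetate benzyl ether
Product: 28 CNP0111873.1
Conditions: H2 (1 atm), 10% Pd/C, EtOAc, rt
Reagents that add atoms: none
Why: Neutral hydrogenolysis of the benzyl ether should free the ring hydroxyl without acyl migration from the cis neighbouring acetate; the unactivated cyclopropane and the esters are stable under these conditions.

**Compound list**
1 | isobutyronitrile | CC(C)C#N | starting material
2 | 3-ethoxycyclopent-2-en-1-one | CCOC1=CC(=O)CC1 | starting material
3 | 2-lithio-2-methylpropanenitrile (formed in situ) | [Li]C(C)(C)C#N | intermediate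
4 | lithium 1-(2-cyanopropan-2-yl)-3-ethoxycyclopent-2-en-1-olate (formed in situ) | CCOC1=CC([O-])(C(C)(C)C#N)CC1.[Li+] | intermediate
5 | 2-methyl-2-(3-oxocyclopent-1-en-1-yl)propanenitrile | CC(C)(C#N)C1=CC(=O)CC1 | intermediate
6 | 2-(3-hydroxy-3-methylcyclopent-1-en-1-yl)-2-methylpropanenitrile | CC(C)(C#N)C1=CC(C)(O)CC1 | intermediate
7 | 2-(3-hydroxy-3-methylcyclopent-1-en-1-yl)-2-methylpropan-1-imine (formed in situ) | CC(C)(C=N)C1=CC(C)(O)CC1 | intermediate
8 | 2-(3-hydroxy-3-methylcyclopent-1-en-1-yl)-2-methylpropanal | CC(C)(C=O)C1=CC(C)(O)CC1 | intermediate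
9 | allyl benzyl ether | C=CCOCc1ccccc1 | starting material
10 | (Z)-3-(benzyloxy)allyllithium (formed in situ) | [Li]C/C=C\OCc1ccccc1 | intermediate
11 | lithium [(Z)-3-(benzyloxy)allyl]diisopinocampheyl(methoxy)borate (formed in situ) | [Li+].CO[B-](C/C=C\OCc1ccccc1)([C@H]1C[C@H]2C[C@@H]([C@@H]1C)C2(C)C)[C@H]1C[C@H]2C[C@@H]([C@@H]1C)C2(C)C | intermediate
12 | B-[(Z)-3-(benzyloxy)allyl]diisopinocampheylborane (formed in situ) | c1ccccc1CO\C=C/CB([C@H]2C[C@H]3C[C@@H]([C@@H]2C)C3(C)C)[C@H]2C[C@H]3C[C@@H]([C@@H]2C)C3(C)C | intermediate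
13 | O-diisopinocampheylboryl ether of 14 (formed in situ) | C=C[C@H](OCc1ccccc1)[C@@H](OB([C@H]2C[C@H]3C[C@@H]([C@@H]2C)C3(C)C)[C@H]2C[C@H]3C[C@@H]([C@@H]2C)C3(C)C)C(C)(C)C1=CC(C)(O)CC1 | intermediate
14 | (3S,4S)-4-(benzyloxy)-2-(3-hydroxy-3-methylcyclopent-1-en-1-yl)-2-methylhex-5-en-3-ol | C=C[C@H](OCc1ccccc1)[C@@H](O)C(C)(C)C1=CC(C)(O)CC1 | intermediate
15 | (4S)-4-(benzyloxy)-2-(3-hydroxy-3-methylcyclopent-1-en-1-yl)-2-methylhex-5-en-3-one | C=C[C@H](OCc1ccccc1)C(=O)C(C)(C)C1=CC(C)(O)CC1 | intermediate
16 | (3R,4S)-4-(benzyloxy)-2-(3-hydroxy-3-methylcyclopent-1-en-1-yl)-2-methylhex-5-en-3-ol | C=C[C@H](OCc1ccccc1)[C@H](O)C(C)(C)C1=CC(C)(O)CC1 | intermediate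
17 | (4S,5R)-4-(benzyloxy)-5-hydroxy-6-(3-hydroxy-3-methylcyclopent-1-en-1-yl)-6-methylheptanal (formed in situ) | O=CCC[C@H](OCc1ccccc1)[C@H](O)C(C)(C)C1=CC(C)(O)CC1 | intermediate
18 | (5S,6R)-5-(benzyloxy)-6-[2-(3-hydroxy-3-methylcyclopent-1-en-1-yl)propan-2-yl]oxan-2-ol | OC1O[C@H](C(C)(C)C2=CC(C)(O)CC2)[C@@H](OCc3ccccc3)CC1 | intermediate
19 | (5S,6R)-5-(benzyloxy)-6-[2-(3-hydroxy-3-methylcyclopent-1-en-1-yl)propan-2-yl]oxan-2-one | O=C1O[C@H](C(C)(C)C2=CC(C)(O)CC2)[C@@H](OCc3ccccc3)CC1 | intermediate
20 | dilithium salt of 19 (lactone enolate and tertiary alkoxide, formed in situ) | [O-]C1=CC[C@H](OCc2ccccc2)[C@@H](C(C)(C)C2=CC(C)([O-])CC2)O1.[Li+].[Li+] | intermediate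
21 | (3Z,5S,6R)-5-(benzyloxy)-3-(hydroxymethylidene)-6-[2-(3-hydroxy-3-methylcyclopent-1-en-1-yl)propan-2-yl]oxan-2-one | O=C1O[C@H](C(C)(C)C2=CC(C)(O)CC2)[C@@H](OCc3ccccc3)C/C1=C/O | intermediate
22 | (3Z,5S,6R)-5-(benzyloxy)-6-[2-(3-hydroxy-3-methylcyclopent-1-en-1-yl)propan-2-yl]-3-{[(4-methylbenzenesulfonyl)oxy]methylidene}oxan-2-one | O=C1O[C@H](C(C)(C)C2=CC(C)(O)CC2)[C@@H](OCc3ccccc3)C/C1=C/OS(=O)(=O)c1ccc(C)cc1 | intermediate
23 | (3Z,5S,6R)-5-(benzyloxy)-6-[2-(3-methylcyclopenta-1,3-dien-1-yl)propan-2-yl]-3-{[(4-methylbenzenesulfonyl)oxy]methylidene}oxan-2-one (formed in situ, in equilibrium with its 1,5-H-shift isomers) | O=C1O[C@H](C(C)(C)C2=CC(C)=CC2)[C@@H](OCc3ccccc3)C/C1=C/OS(=O)(=O)c1ccc(C)cc1 | intermediate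
24 | pentacyclic Diels–Alder adduct: cyclohexane bridged 1,4 by the δ-lactone (2-oxabicyclo[2.2.2]octan-3-one) and fused through the lactone α-carbon and the adjacent quaternary carbon to a 2-methylnorborn-2-ene; tosylate exo on the norbornene carbon next to the lactone α-carbon; benzyloxy cis to the lactone bridge | O=C4[C@]12C[C@H](OCc6ccccc6)[C@H](O4)C(C)(C)[C@]13C[C@H]([C@@H]2OS(=O)(=O)c7ccc(C)cc7)C(C)=C3 | intermediate
25 | nortricyclyl acetate lactone: as 24 with the cyclopropane closed between the former tosyloxy carbon and the methyl-bearing alkene carbon and an acetate on the former alkene CH, on the CH2-bridge side | O=C4[C@]12C[C@H](OCc6ccccc6)[C@H](O4)C(C)(C)[C@]13C[C@@H]1[C@H]2[C@]1(C)[C@H]3OC(C)=O | intermediate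
26 | benzyl-protected triol: the target skeleton with free CH2OH, free ring secondary OH next to CMe2, free nortricyclyl OH and benzyl ether on the remaining ring oxygen | OC[C@]12C[C@H](OCc4ccccc4)[C@H](O)C(C)(C)[C@]13C[C@@H]1[C@H]2[C@]1(C)[C@H]3O | intermediate
27 | triacetate benzyl ether: the target with its free hydroxyl benzylated | CC(=O)OC[C@]12C[C@H](OCc4ccccc4)[C@H](OC(C)=O)C(C)(C)[C@]13C[C@@H]1[C@H]2[C@]1(C)[C@H]3OC(C)=O | intermediate
28 | CNP0111873.1 | CC(=O)OC[C@]12C[C@H](O)[C@H](OC(C)=O)C(C)(C)[C@]13C[C@@H]1[C@H]2[C@]1(C)[C@H]3OC(C)=O | target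

**Step count and risks**
Total step count: 15. Longest linear sequence: 15 steps (from 1 and 2; 9 enters at step 4).

Step 11. What may go wrong: the β-sulfonyloxy alkylidene lactone may be too weak a dienophile for the strained transannular approach, so that intermolecular dimerisation of the cyclopentadiene, cycloaddition through the methyl-terminated diene tautomer or approach with the lactone carbonyl endo compete. The fallback sets out from 22 and comes back at 24. Miyaura borylation of the enol tosylate (B2pin2, PdCl2(PPh3)2, PPh3, KOPh, PhMe, 50 °C) should give, with retention of geometry, the (Z)-alkenyl pinacolboronate F1, whose vacant boron p-orbital makes the alkene a stronger dienophile. Under the PPTS conditions of step 11 it should pass through the boryl cyclopentadiene F2 to the exo-boryl cycloadduct F3. Oxidation of the C–B bond with retention (NaBO3·4H2O, THF/H2O) should give the exo alcohol F4, and Ts2O, pyridine, DMAP should convert it to 24.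

Step 12. What may go wrong: ionisation is slowed by the acyl-substituted quaternary carbon next to the tosylate, and the forcing conditions then needed allow Wagner–Meerwein shifts or capture of acetate at the neopentyl carbon to compete with cyclopropane closure. The fallback sets out from 24 and comes back at 27, skipping 25 and 26, by removing the carbonyl before the ionisation. LiBH4 in THF should open the lactone without touching the hindered tosylate and give the diol tosylate F5; Ac2O, pyridine, DMAP should give the diacetate tosylate F6; buffered acetolysis (AcOH, NaOAc, 80 °C) of this less deactivated substrate should close the cyclopropane and deliver 27 directly.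

Step 7. What may go wrong: branched hydroformylation or rhodium hydride isomerisation of the allylic ether to an enol ether erodes the linear aldehyde. The fallback sets out from 16 and comes back at 19. Acylation of the secondary alcohol (acryloyl chloride, i-Pr2NEt, DMAP, CH2Cl2) should give the acrylate F7; ring-closing metathesis (Grubbs second-generation catalyst, CH2Cl2, 40 °C) should give the α,β-unsaturated δ-lactone F8; conjugate reduction (L-Selectride, THF, −78 °C; aq. NH4Cl) should give 19.

**Further compounds**
F1 | step 11 | (3Z,5S,6R)-5-(benzyloxy)-6-[2-(3-hydroxy-3-methylcyclopent-1-en-1-yl)propan-2-yl]-3-[(4,4,5,5-tetramethyl-1,3,2-dioxaborolan-2-yl)methylidene]oxan-2-one | O=C1O[C@H](C(C)(C)C2=CC(C)(O)CC2)[C@@H](OCc3ccccc3)C/C1=C/B1OC(C)(C)C(C)(C)O1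
F2 | step 11 | boryl cyclopentadiene: F1 dehydrated to the 3-methylcyclopenta-1,3-dien-1-yl compound (formed in situ) | O=C1O[C@H](C(C)(C)C2=CC(C)=CC2)[C@@H](OCc3ccccc3)C/C1=C/B1OC(C)(C)C(C)(C)O1
F3 | step 11 | exo-boryl Diels–Alder adduct (24 with pinacolboryl in place of tosyloxy) | O=C4[C@]12C[C@H](OCc6ccccc6)[C@H](O4)C(C)(C)[C@]13C[C@H]([C@@H]2B5OC(C)(C)C(C)(C)O5)C(C)=C3
F4 | step 11 | exo-hydroxy Diels–Alder adduct (24 with OH in place of tosyloxy) | O=C4[C@]12C[C@H](OCc6ccccc6)[C@H](O4)C(C)(C)[C@]13C[C@H]([C@@H]2O)C(C)=C3
F5 | step 12 | diol tosylate (24 with the lactone reduced to CH2OH and secondary OH) | OC[C@]12C[C@H](OCc6ccccc6)[C@H](O)C(C)(C)[C@]13C[C@H]([C@@H]2OS(=O)(=O)c7ccc(C)cc7)C(C)=C3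
F6 | step 12 | diacetate tosylate (diacetate of F5) | CC(=O)OC[C@]12C[C@H](OCc6ccccc6)[C@H](OC(C)=O)C(C)(C)[C@]13C[C@H]([C@@H]2OS(=O)(=O)c7ccc(C)cc7)C(C)=C3
F7 | step 7 | (3R,4S)-4-(benzyloxy)-2-(3-hydroxy-3-methylcyclopent-1-en-1-yl)-2-methylhex-5-en-3-yl prop-2-enoate | C=C[C@H](OCc1ccccc1)[C@H](OC(=O)C=C)C(C)(C)C1=CC(C)(O)CC1
F8 | step 7 | (5S,6R)-5-(benzyloxy)-6-[2-(3-hydroxy-3-methylcyclopent-1-en-1-yl)propan-2-yl]-5,6-dihydro-2H-pyran-2-one | O=C1C=C[C@H](OCc2ccccc2)[C@@H](C(C)(C)C2=CC(C)(O)CC2)O1
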